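## Retrosynthetic overview
1. The only ring, the 1,2-dioxane, is formed last, on the complete acyclic C22 chain. The acyclic 6-oxo-2-enoate, H2O2 and MeOH are joined in one flask.
2. Bond order in that flask: O–C6 by reversible perhydrate formation, then O–C3 by a catalyst-controlled 6-exo peroxy-Michael closure that sets C3, then C6–OMe by anomerically controlled methanolysis that sets C6.
3. The acyclic keto-trienynoate is cut at C11–C12 (Sonogashira) into an E-iodoalkene and a terminal alkyne keto-enoate.
4. The E-iodoalkene comes from dec-9-en-1-ol by oxidation and Takai olefination.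
5. The alkyne keto-enoate comes from hex-5-ynenitrile and but-3-enylmagnesium bromide (C5–C6), then ozonolysis and Wittig olefination (C2=C3).

Assumption: the presumed biosynthesis is taken as peroxide addition to the C6 ketone of a 6-oxo-2-enoic fatty acid, conjugate closure of the OOH group onto C3, and exchange of the hemiketal OH for OMe.

## Route

Step 1
Reactants: 1 dec-9-en-1-ol
Product: 2 dec-9-enal
Conditions: TEMPO (2,2,6,6-tetramethylpiperidin-1-oxyl, 10 mol %), PhI(OAc)2 (1.1 equiv), CH2Cl2, rt
Reagents that add atoms: none
Why: Oxoammonium-mediated alcohol oxidation stops at the aldehyde and leaves the terminal alkene untouched; no stereocentre is formed.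

Step 2
Reactants: 2 dec-9-enal
Product: 3 (1E)-1-iodoundeca-1,10-diene
Conditions: CrCl2 (6 equiv), CHI3 (2 equiv), 1,4-dioxane/THF 6:1, 0 °C to rt
Reagents that add atoms: iodoform, IC(I)I
Why: Takai olefination, in which the geminal dichromium carbenoid adds to the aldehyde and eliminates from the less crowded adduct, gives the E-iodoalkene (about 10:1 in dioxane-rich solvent) and so fixes the C12=C13 geometry.

Step 3
Reactants: 4 hex-5-ynenitrile; 5 but-3-enylmagnesium bromide
Product: 7 dec-1-en-9-yn-5-one, via bromomagnesium ketiminate 6 (not isolated)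
Conditions: 5 (1.05 equiv), THF, 0 °C to rt; then CuBr·SMe2 (5 mol %), 5 (1.4 equiv), 60 °C; then 1 M HCl, 0 °C to rt
Reagents that add atoms: water, O
Why: In this copper-assisted Grignard addition to a nitrile, the first equivalent only deprotonates the alkyne, the second adds once because the ketiminate resists further attack, and acid hydrolysis frees the ketone; no stereocentre is formed.

Step 4
Reactants: 7 dec-1-en-9-yn-5-one; 8 methyl (triphenylphosphoranylidene)acetate
Product: 11 methyl (E)-6-oxoundec-2-en-10-ynoate, via ozonide 9 (not isolated), via 4-oxonon-8-ynal 10 (not isolated)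
Conditions: O3, CH2Cl2, −78 °C (Sudan Red 7B end point); PPh3 (1.05 equiv), −78 °C to rt; then 8 (2.5 equiv), rt
Reagents that add atoms: ozone, [O-][O+]=O (supplies the aldehyde oxygen of 10, which leaves again in the olefination)
Why: Ozonolysis is chemoselective because a terminal alkene reacts orders of magnitude faster than a terminal alkyne, and the in-flask Wittig olefination with the stabilised ylide attacks only the aldehyde, not the ketone, to give the E-enoate (>15:1).

Step 5
Reactants: 3 (1E)-1-iodoundeca-1,10-diene; 11 methyl (E)-6-oxoundec-2-en-10-ynoate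
Product: 12 methyl (2E,12E)-6-oxodocosa-2,12,21-trien-10-ynoate
Conditions: PdCl2(PPh3)2 (3 mol %), CuI (6 mol %), Et3N (3 equiv), degassed THF, rt
Reagents that add atoms: none
Why: In this Sonogashira coupling, oxidative addition of zerovalent palladium to the alkenyl iodide and reductive elimination both go with retention, so the E geometry is carried over, and the tertiary amine base cannot add to the enoate.

Step 6
Reactants: 12 methyl (2E,12E)-6-oxodocosa-2,12,21-trien-10-ynoate
Product: 15 methyl 2-[(3S,6R)-6-[(6E)-hexadeca-6,15-dien-4-yn-1-yl]-6-methoxy-1,2-dioxan-3-yl]acetate, via ketone perhydrate 13 (not isolated), via peroxyhemiketal 14 (not isolated)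
Conditions: urea·H2O2 (3 equiv), 3-[[3,5-bis(trifluoromethyl)phenyl]amino]-4-[[(8α,9S)-6′-methoxycinchonan-9-yl]amino]cyclobut-3-ene-1,2-dione (10 mol %), CH2Cl2, 0 °C to rt; filter; then MeOH, TsOH·H2O (25 mol %), rt
Reagents that add atoms: hydrogen peroxide (delivered as urea·H2O2), OO; methanol, CO
Why: Proposed new method: H2O2 adds reversibly to the C6 ketone to give the rapidly racemising perhydrate 13, and the oxidation-resistant squaramide catalyst binds the enoate carbonyl with its N–H pair while its quinuclidine nitrogen deprotonates the OOH group (the two roles that an achiral secondary amine and a fluorinated alcohol play in the known racemic peroxy-Michael cyclisation of hydroperoxy ketals, which has no background reaction without base), so it selects one of the two mirror-image chair transition states of the 6-exo-trig oxa-Michael closure and sets C3 as S in a dynamic kinetic asymmetric transformation whose closest known relatives are hemiketalisation/oxa-Michael cascades of hydroxy enones and intramolecular oxa-Michael additions to unsaturated esters under bifunctional amine/hydrogen-bond-donor catalysis; acid then ionises hemiketal 14 to a peroxycarbenium ion that takes up MeOH reversibly, so C6 ends as R under thermodynamic control (OMe axial by the anomeric effect, both carbon chains equatorial, OMe cis to CH2CO2Me).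

## Compound list
1 | dec-9-en-1-ol | C=CCCCCCCCCO | starting material
2 | dec-9-enal | C=CCCCCCCCC=O | intermediate
3 | (1E)-1-iodoundeca-1,10-diene | C=CCCCCCCC/C=C/I | intermediate
4 | hex-5-ynenitrile | C#CCCCC#N | starting material
5 | but-3-enylmagnesium bromide | C=CCC[Mg]Br | starting material
6 | bromomagnesium ketiminate of dec-1-en-9-yn-5-one, alkyne terminus also magnesiated | C=CCCC(=N[Mg]Br)CCCC#C[Mg]Br | intermediate
7 | dec-1-en-9-yn-5-one | C=CCCC(=O)CCCC#C | intermediate
8 | methyl (triphenylphosphoranylidene)acetate | COC(=O)C=P(c1ccccc1)(c1ccccc1)c1ccccc1 | starting material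
9 | 1-(1,2,4-trioxolan-3-yl)oct-7-yn-3-one | C#CCCCC(=O)CCC1OCOO1 | intermediate
10 | 4-oxonon-8-ynal | C#CCCCC(=O)CCC=O | intermediate
11 | methyl (E)-6-oxoundec-2-en-10-ynoate | C#CCCCC(=O)CC/C=C/C(=O)OC | intermediate
12 | methyl (2E,12E)-6-oxodocosa-2,12,21-trien-10-ynoate | C=CCCCCCCC/C=C/C#CCCCC(=O)CC/C=C/C(=O)OC | intermediate
13 | methyl (2E,12E)-6-hydroperoxy-6-hydroxydocosa-2,12,21-trien-10-ynoate (C6 labile) | C=CCCCCCCC/C=C/C#CCCCC(O)(OO)CC/C=C/C(=O)OC | intermediate
14 | methyl 2-[(3S)-6-[(6E)-hexadeca-6,15-dien-4-yn-1-yl]-6-hydroxy-1,2-dioxan-3-yl]acetate (C6 anomers interconvert) | C=CCCCCCCC/C=C/C#CCCCC1(O)CC[C@@H](CC(=O)OC)OO1 | intermediate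
15 | methyl 2-[(3S,6R)-6-[(6E)-hexadeca-6,15-dien-4-yn-1-yl]-6-methoxy-1,2-dioxan-3-yl]acetate | C=CCCCCCCC/C=C/C#CCCC[C@]1(OC)CC[C@@H](CC(=O)OC)OO1 | target

## Counts
Total steps: 6.
Longest linear sequence: 4 steps (1 → 2 → 3 → 12 → 15, or equally 4 → 7 → 11 → 12 → 15).

## Three steps most likely to fail

**Step 6.**
- The stationary concentration of 13 is low.
- The catalyst nitrogen can be slowly oxidised.
- The hemiketal OH can close in a 5-exo mode instead.
- The level of asymmetric induction is untested.
- The sense of induction cannot be predicted, so the S assignment at C3 with this catalyst is provisional. It has to be checked against the optical rotation of the natural product. If it proves opposite, the quinidine-derived pseudoenantiomer of the catalyst is used instead.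

The fallback sets out from 12 and returns at 15. It drops asymmetric catalysis for a stepwise racemic closure followed by resolution.
- Urea·H2O2 with Sc(OTf)3 (10 mol %) in MeOH gives the racemic hydroperoxy ketal methyl (2E,12E)-6-hydroperoxy-6-methoxydocosa-2,12,21-trien-10-ynoate F1.
- Et2NH in CF3CH2OH at rt closes it to the racemic 6-methoxy-1,2-dioxane as a mixture of C6 epimers F2.
- TsOH·H2O in MeOH equilibrates this mixture to the racemic target F3.
- Preparative chromatography on an amylose tris(3,5-dimethylphenylcarbamate) phase separates 15 from its enantiomer F4.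

**Step 3.** α-Deprotonation of the nitrile, self-condensation and sluggish addition can lower the yield. The fallback sets out from 4 and 5 and returns at 7. It goes through the alcohol oxidation level instead of the nitrile.
- i-Bu2AlH (CH2Cl2, −78 °C, then aqueous acid) reduces 4 to hex-5-ynal F5.
- Grignard reagent 5 adds to the aldehyde at −78 °C, faster than it deprotonates the alkyne, to give racemic dec-1-en-9-yn-5-ol F6.
- Dess–Martin periodinane oxidises this alcohol to 7.

**Step 2.** The Z-iodoalkene forms as a minor product and is hard to remove, and it would carry through to 12. The fallback sets out from 2 and returns at 3. It sets the geometry by syn-hydrometalation instead of olefination.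
- Dimethyl (1-diazo-2-oxopropyl)phosphonate with K2CO3 in MeOH converts 2 into undec-1-en-10-yne F7.
- Cp2Zr(H)Cl (1.05 equiv, THF, rt) adds to the alkyne in preference to the alkene to give the alkenylzirconocene chloride Cp2Zr(Cl)[(E)-undeca-1,10-dien-1-yl] F8.
- I2 at 0 °C cleaves this with retention to give geometrically pure 3.

## Further compounds
F1 | step 6 | methyl (2E,12E)-6-hydroperoxy-6-methoxydocosa-2,12,21-trien-10-ynoate (racemic) | C=CCCCCCCC/C=C/C#CCCCC(OC)(OO)CC/C=C/C(=O)OC
F2 | step 6 | methyl 2-[6-[(6E)-hexadeca-6,15-dien-4-yn-1-yl]-6-methoxy-1,2-dioxan-3-yl]acetate, racemic mixture of C6 epimers | C=CCCCCCCC/C=C/C#CCCCC1(OC)CCC(CC(=O)OC)OO1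
F3 | step 6 | racemic target, (3S,6R) and (3R,6S) 1:1 | C=CCCCCCCC/C=C/C#CCCC[C@]1(OC)CC[C@@H](CC(=O)OC)OO1.C=CCCCCCCC/C=C/C#CCCC[C@@]1(OC)CC[C@H](CC(=O)OC)OO1
F4 | step 6 | enantiomer of the target, (3R,6S) | C=CCCCCCCC/C=C/C#CCCC[C@@]1(OC)CC[C@H](CC(=O)OC)OO1
F5 | step 3 | hex-5-ynal | C#CCCCC=O
F6 | step 3 | dec-1-en-9-yn-5-ol (racemic) | C=CCCC(O)CCCC#C
F7 | step 2 | undec-1-en-10-yne | C=CCCCCCCCC#C
F8 | step 2 | chlorobis(cyclopentadienyl)[(E)-undeca-1,10-dien-1-yl]zirconium | C=CCCCCCCC/C=C/[Zr+2]Cl.c1cc[cH-]c1.c1cc[cH-]c1
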